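Ring C is cut at O1–C8a and C4–C4a. Ring A then arrives as an aryne, and the O1–C2–C3–C4 chain with ring B arrives as one enolate. The feature exploited is the ortho relationship on ring A between C8a (bonded to O1) and C4a (bonded to C4), with the C5 oxygen on the far side of C4a. A 3,5-dialkoxybenzyne maps onto this pattern when a nucleophile enters at its open terminus. In one operation the enolate oxygen is arylated and the resulting aryl anion is acylated, which closes the pyranone. The precursors are a bis-MOM 2-silylaryl triflate and the preformed sodium enolate of an alpha-formyl arylacetate whose ring B holds bromine in place of prenyl.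

Key step: step 9

Remark on ring B: 5-bromovanillin has its free OH para and its OMe meta to the formyl group. Ring B needs the reverse (4'-OMe between 3'-OH and C5'), so the methyl group is moved to the other oxygen in steps 5 and 6.
Remark on the ester: the ester alkyl group leaves as alkoxide in step 9 and is a spectator. Ethyl is used because ethyl diazoacetate is the commercial diazo ester.
Remark on 13: it is drawn as the hydrogen-bonded Z enol, in tautomeric equilibrium with the aldehyde form (ethyl 2-aryl-3-oxopropanoate). The target has no stereocentre.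

Step 1
Reactants: 1 phloroglucinol
Product: 2 3,5-bis(methoxymethoxy)phenol
Conditions: MOMCl (2.0 equiv), i-Pr2NEt (2.2 equiv), DMF, 0 °C to rt; chromatography
Reagents that add atoms: chloromethyl methyl ether (MOMCl), COCCl
Why: MOM protection (O-alkylation of a phenol with an alpha-chloro ether) of three equivalent hydroxyls with two equivalents of reagent should give a statistical mixture free of regioisomers, from which the bis-ether is separated and the mono-ether recycled.

Step 2
Reactants: 2 3,5-bis(methoxymethoxy)phenol
Product: 3 2-bromo-3,5-bis(methoxymethoxy)phenol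
Conditions: NBS (1.0 equiv), CH2Cl2, −78 °C to 0 °C
Reagents that add atoms: N-bromosuccinimide, O=C1CCC(=O)N1Br
Why: Electrophilic aromatic bromination should favour the two equivalent positions ortho to the free OH, by number, by hydrogen-bond delivery of NBS in a non-polar solvent and by the crowding of C4 between two MOM ethers, and any para isomer is removed by chromatography.

Step 3
Reactants: 3 2-bromo-3,5-bis(methoxymethoxy)phenol
Product: 4 [2-bromo-3,5-bis(methoxymethoxy)phenoxy]trimethylsilane
Conditions: HMDS, THF, 65 °C; evaporation
Reagents that add atoms: hexamethyldisilazane, C[Si](C)(C)N[Si](C)(C)C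
Why: O-silylation of the phenol with HMDS is driven by loss of ammonia and needs neither acid nor strong base, so the bromide and the MOM ethers are untouched and the crude silyl ether can be carried on.

Step 4
Reactants: 4 [2-bromo-3,5-bis(methoxymethoxy)phenoxy]trimethylsilane
Product: 7 3,5-bis(methoxymethoxy)-2-(trimethylsilyl)phenyl trifluoromethanesulfonate, via aryllithium 5 (not isolated), via lithium 2-silylphenoxide 6 (not isolated)
Conditions: n-BuLi (1.1 equiv), THF, −78 °C; then Tf2O (1.2 equiv), −78 °C
Reagents that add atoms: trifluoromethanesulfonic anhydride, O=S(=O)(OS(=O)(=O)C(F)(F)F)C(F)(F)F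
Why: Bromine–lithium exchange outruns MOM-directed deprotonation at −78 °C, aryllithium 5 undergoes a retro-Brook (1,3 oxygen-to-carbon) silyl shift driven by formation of phenoxide 6, and O-sulfonylation of 6 gives the 2-silylaryl triflate.

Step 5
Reactants: 8 5-bromovanillin (3-bromo-4-hydroxy-5-methoxybenzaldehyde)
Product: 9 3-bromo-4,5-dihydroxybenzaldehyde
Conditions: AlCl3 (1.2 equiv), pyridine (4.4 equiv), CH2Cl2, reflux; aq. HCl work-up
Reagents that add atoms: none
Why: In this Lewis acid-assisted aryl methyl ether cleavage aluminium binds the free phenol and chelates the neighbouring methoxy oxygen, so pyridine removes that methyl group by SN2 attack while the aldehyde and the bromide stay intact.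

Step 6
Reactants: 9 3-bromo-4,5-dihydroxybenzaldehyde
Product: 10 3-bromo-5-hydroxy-4-methoxybenzaldehyde
Conditions: DBU (1.0 equiv), MeI (1.05 equiv), DMF, rt
Reagents that add atoms: iodomethane, CI
Why: In this regioselective Williamson etherification one equivalent of base deprotonates only the 4-OH, the more acidic one through conjugation with the para formyl group and the ortho bromine, so the monoanion is methylated at O4 and the 5-OH stays free.

Step 7
Reactants: 10 3-bromo-5-hydroxy-4-methoxybenzaldehyde
Product: 11 3-bromo-4-methoxy-5-(methoxymethoxy)benzaldehyde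
Conditions: MOMCl (1.3 equiv), i-Pr2NEt, CH2Cl2, 0 °C to rt
Reagents that add atoms: chloromethyl methyl ether (MOMCl), COCCl
Why: MOM protection of the one remaining phenol installs a group that tolerates fluoride, alkoxide and palladium catalysis and that falls together with the ring A MOM ethers in the last step.

Step 8
Reactants: 11 3-bromo-4-methoxy-5-(methoxymethoxy)benzaldehyde; 12 ethyl diazoacetate
Product: 13 ethyl (Z)-2-[3-bromo-4-methoxy-5-(methoxymethoxy)phenyl]-3-hydroxyprop-2-enoate (enol of the alpha-formyl arylacetate)
Conditions: 12 (1.3 equiv, slow addition), HBF4·OEt2 (10 mol %), CH2Cl2, −78 °C; Et3N quench at −78 °C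
Reagents that add atoms: ethyl diazoacetate 12, CCOC(=O)C=[N+]=[N-]
Why: In this acid-catalysed aldehyde–diazoacetate homologation (the aryl-shift counterpart of the Roskamp reaction) the diazo carbon adds to the protonated formyl group and the para-methoxy-bearing aryl group migrates to the diazonium carbon as N2 leaves, which gives the alpha-formyl ester as its hydrogen-bonded Z enol, while low temperature, a catalytic acid charge and the absence of a protic nucleophile should keep the MOM ether in place.

Step 9
Reactants: 13 ethyl (Z)-2-[3-bromo-4-methoxy-5-(methoxymethoxy)phenyl]-3-hydroxyprop-2-enoate; 7 3,5-bis(methoxymethoxy)-2-(trimethylsilyl)phenyl trifluoromethanesulfonate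
Product: 17 3-[3-bromo-4-methoxy-5-(methoxymethoxy)phenyl]-5,7-bis(methoxymethoxy)chromen-4-one, via sodium enolate 14 (not isolated), via aryne 15 (not isolated), via aryl anion 16 (not isolated)
Conditions: NaH (1.0 equiv), THF, 0 °C; then 7 (1.5 equiv), CsF (4 equiv), THF, 65 °C
Reagents that add atoms: none
Why: Proposed new method: fluoride removes the silyl group of 7 and triflate departs to give aryne 15, the oxygen of enolate 14 adds to the aryne carbon remote from the flanking OMOM group (bond O1–C8a), and aryl anion 16, born next to that OMOM group, attacks the cis ethyl ester and expels ethoxide (bond C4–C4a). The closest known reaction types are the CsF-mediated annulation of arynes with methyl salicylates to xanthones, of which this is the open-chain vinylogue, and the acyl-alkylation of arynes with beta-keto esters, which marks the competing carbon pathway. Ring C closes in a 6-exo-trig mode on the ester carbonyl, and no stereocentre is created. Site selectivity on the aryne comes from the inductively withdrawing alkoxy group at its C3, which distorts the triple bond so that nucleophiles enter at C1 and the charge builds up at C2, the future C4a. Oxygen over carbon arylation is the open point and is favoured because the enolate carbon already carries aryl, ester and CH–O groups and would have to become a crowded quaternary centre, whereas the charge of this vinylogous carboxylate rests mainly on oxygen. Preforming the sodium enolate takes every O–H proton out of the flask, so 16 cannot be quenched before acyl transfer, sodium chelation in THF holds the enolate oxygen and the ester on the same side of C2=C3 as the closure requires, and the excess of 7 absorbs the ethoxide set free.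

Step 10
Reactants: 17 3-[3-bromo-4-methoxy-5-(methoxymethoxy)phenyl]-5,7-bis(methoxymethoxy)chromen-4-one; 18 tributyl(3-methylbut-2-enyl)stannane
Product: 19 3-[4-methoxy-3-(methoxymethoxy)-5-(3-methylbut-2-enyl)phenyl]-5,7-bis(methoxymethoxy)chromen-4-one
Conditions: 18 (1.5 equiv), Pd(PPh3)4 (5 mol %), DMF, 100 °C
Reagents that add atoms: tributyl(3-methylbut-2-enyl)stannane 18, CCCC[Sn](CCCC)(CCCC)CC=C(C)C
Why: In this Stille coupling zerovalent palladium inserts into the aryl C–Br bond, the allyl unit is passed from tin to palladium and reductive elimination at the unsubstituted allyl terminus should give the linear prenyl arene, under neutral conditions that leave the chromone and the MOM ethers alone.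

Step 11
Reactants: 19 3-[4-methoxy-3-(methoxymethoxy)-5-(3-methylbut-2-enyl)phenyl]-5,7-bis(methoxymethoxy)chromen-4-one
Product: 20 5,7-dihydroxy-3-[3-hydroxy-4-methoxy-5-(3-methylbut-2-enyl)phenyl]chromen-4-one (target)
Conditions: 3 M aq. HCl, MeOH, 50 °C
Reagents that add atoms: none
Why: Acid-catalysed transacetalisation to methanol removes all three MOM ethers in one operation, and the prenyl group should survive because its only ortho oxygen is the 4'-methyl ether, so no chroman can form, and dilute acid at mild temperature adds only slowly to a trisubstituted alkene.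

Compound list
1 | phloroglucinol | Oc1cc(O)cc(O)c1 | starting material
2 | 3,5-bis(methoxymethoxy)phenol | COCOc1cc(O)cc(OCOC)c1 | intermediate
3 | 2-bromo-3,5-bis(methoxymethoxy)phenol | COCOc1cc(O)c(Br)c(OCOC)c1 | intermediate
4 | [2-bromo-3,5-bis(methoxymethoxy)phenoxy]trimethylsilane | COCOc1cc(O[Si](C)(C)C)c(Br)c(OCOC)c1 | intermediate
5 | 2,4-bis(methoxymethoxy)-6-(trimethylsilyloxy)phenyllithium (not isolated) | COCOc1cc(O[Si](C)(C)C)c([Li])c(OCOC)c1 | intermediate
6 | lithium 3,5-bis(methoxymethoxy)-2-(trimethylsilyl)phenoxide (not isolated) | COCOc1cc([O-])c([Si](C)(C)C)c(OCOC)c1.[Li+] | intermediate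
7 | 3,5-bis(methoxymethoxy)-2-(trimethylsilyl)phenyl trifluoromethanesulfonate | COCOc1cc(OCOC)c([Si](C)(C)C)c(OS(=O)(=O)C(F)(F)F)c1 | intermediate
8 | 5-bromovanillin | COc1cc(C=O)cc(Br)c1O | starting material
9 | 3-bromo-4,5-dihydroxybenzaldehyde | O=Cc1cc(O)c(O)c(Br)c1 | intermediate
10 | 3-bromo-5-hydroxy-4-methoxybenzaldehyde | COc1c(O)cc(C=O)cc1Br | intermediate
11 | 3-bromo-4-methoxy-5-(methoxymethoxy)benzaldehyde | COCOc1cc(C=O)cc(Br)c1OC | intermediate
12 | ethyl diazoacetate | CCOC(=O)C=[N+]=[N-] | starting material
13 | ethyl (Z)-2-[3-bromo-4-methoxy-5-(methoxymethoxy)phenyl]-3-hydroxyprop-2-enoate (enol of the 3-oxopropanoate) | CCOC(=O)/C(=C\O)c1cc(Br)c(OC)c(OCOC)c1 | intermediate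
14 | sodium (Z)-enolate of 13 (not isolated) | CCOC(=O)/C(=C\[O-])c1cc(Br)c(OC)c(OCOC)c1.[Na+] | intermediate
15 | 3,5-bis(methoxymethoxy)benzyne (not isolated) | COCOC1=CC(OCOC)=CC#C1 | intermediate
16 | aryl anion from O-arylation, ethyl (Z)-3-[2-sodio-3,5-bis(methoxymethoxy)phenoxy]-2-arylacrylate (not isolated) | CCOC(=O)/C(=C\OC1=CC(OCOC)=CC(OCOC)=[C-]1)c1cc(Br)c(OC)c(OCOC)c1.[Na+] | intermediate
17 | 3-[3-bromo-4-methoxy-5-(methoxymethoxy)phenyl]-5,7-bis(methoxymethoxy)chromen-4-one | COCOc1cc(OCOC)c2c(c1)occ(-c1cc(Br)c(OC)c(OCOC)c1)c2=O | intermediate
18 | tributyl(3-methylbut-2-enyl)stannane | CCCC[Sn](CCCC)(CCCC)CC=C(C)C | starting material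
19 | 3-[4-methoxy-3-(methoxymethoxy)-5-(3-methylbut-2-enyl)phenyl]-5,7-bis(methoxymethoxy)chromen-4-one | COCOc1cc(OCOC)c2c(c1)occ(-c1cc(CC=C(C)C)c(OC)c(OCOC)c1)c2=O | intermediate
20 | 5,7-dihydroxy-3-[3-hydroxy-4-methoxy-5-(3-methylbut-2-enyl)phenyl]chromen-4-one | COc1c(O)cc(-c2coc3cc(O)cc(O)c3c2=O)cc1CC=C(C)C | target

Total step count: 11. Longest linear sequence: 7 (steps 1–4 or steps 5–8, then steps 9–11).

Steps most likely to fail

**1. Step 9.**
- The ambident enolate may be arylated through carbon, after which the aryl anion takes the formyl group instead of the ester.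
- Oxygen arylation may proceed from the enolate rotamer that holds oxygen trans to the ester, which leaves the anion out of reach of the acyl carbon.
- The ethoxide set free may intercept the aryne.
- The fallback is the classical deoxybenzoin construction. It sets out from 13 and 1 and comes back at 17.
- Hot aqueous NaOH cleaves 13 by retro-Claisen deformylation and saponification to [3-bromo-4-methoxy-5-(methoxymethoxy)phenyl]acetic acid F1.
- Friedel–Crafts acylation of phloroglucinol 1 with this acid in BF3·OEt2 at 85 °C, during which the MOM ether is lost, should give 2-(3-bromo-5-hydroxy-4-methoxyphenyl)-1-(2,4,6-trihydroxyphenyl)ethanone F2.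
- One-carbon closure with DMF, BF3·OEt2 and MsCl supplies C2 and gives 3-(3-bromo-5-hydroxy-4-methoxyphenyl)-5,7-dihydroxychromen-4-one F3.
- MOMCl with NaH in DMF protects all three phenols and returns 17.

**2. Step 8.**
- Hydride instead of aryl may migrate after the diazoacetate addition (the Roskamp pathway).
- The strong acid may strip the MOM ether.
- The fallback is a stepwise chain extension followed by formylation. It sets out from 11 and comes back at 13.
- Van Leusen reductive cyanation (TosMIC, t-BuOK, DME, −30 °C, then MeOH, reflux) gives [3-bromo-4-methoxy-5-(methoxymethoxy)phenyl]acetonitrile F4.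
- Pinner ethanolysis (HCl, EtOH, then water) gives ethyl (3-bromo-5-hydroxy-4-methoxyphenyl)acetate F5 with loss of the MOM group.
- MOMCl and i-Pr2NEt restore the MOM group in ethyl [3-bromo-4-methoxy-5-(methoxymethoxy)phenyl]acetate F6.
- Crossed Claisen condensation with ethyl formate and NaH in THF, followed by mild acidification, returns 13.

**3. Step 10.**
- The allyl unit may be transferred through its substituted terminus.
- The stannane may be lost by protodestannylation before it couples.
- The fallback builds the prenyl group in two stages without any ambiguity of allyl terminus. It sets out from 17 and comes back at 19.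
- Stille coupling with allyltributylstannane (Pd(PPh3)4, DMF, 100 °C) gives 3-[3-allyl-4-methoxy-5-(methoxymethoxy)phenyl]-5,7-bis(methoxymethoxy)chromen-4-one F7.
- Cross-metathesis with excess 2-methylbut-2-ene (second-generation Grubbs catalyst, CH2Cl2, 40 °C) converts the terminal alkene into the trisubstituted one of 19.

Further compounds
F1 | step 9 | [3-bromo-4-methoxy-5-(methoxymethoxy)phenyl]acetic acid | COCOc1cc(CC(=O)O)cc(Br)c1OC
F2 | step 9 | 2-(3-bromo-5-hydroxy-4-methoxyphenyl)-1-(2,4,6-trihydroxyphenyl)ethanone | COc1c(O)cc(CC(=O)c2c(O)cc(O)cc2O)cc1Br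
F3 | step 9 | 3-(3-bromo-5-hydroxy-4-methoxyphenyl)-5,7-dihydroxychromen-4-one | COc1c(O)cc(-c2coc3cc(O)cc(O)c3c2=O)cc1Br
F4 | step 8 | [3-bromo-4-methoxy-5-(methoxymethoxy)phenyl]acetonitrile | COCOc1cc(CC#N)cc(Br)c1OC
F5 | step 8 | ethyl (3-bromo-5-hydroxy-4-methoxyphenyl)acetate | CCOC(=O)Cc1cc(O)c(OC)c(Br)c1
F6 | step 8 | ethyl [3-bromo-4-methoxy-5-(methoxymethoxy)phenyl]acetate | CCOC(=O)Cc1cc(Br)c(OC)c(OCOC)c1
F7 | step 10 | 3-[3-allyl-4-methoxy-5-(methoxymethoxy)phenyl]-5,7-bis(methoxymethoxy)chromen-4-one | COCOc1cc(OCOC)c2c(c1)occ(-c1cc(CC=C)c(OC)c(OCOC)c1)c2=O
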